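**Plan**

- Retrosynthesis: the hydroperoxide goes back to the trisubstituted side-chain alkene (ene reaction), the acetate to the alcohol and then the ketone, and the cyclopropane CH2 to a cis ring alkene. In the resulting butenolide-fused cyclooctadienone the ring CH2–CH(CH3) σ-bond lies γ,δ to the ring C=O, a Claisen retron inside the eight-membered carbocycle. Cutting it gives a butenolide-fused 2-methylene-6-(E)-propenyl-3,6-dihydro-2H-pyran.
- The pyran O–C(=CH2) bond is then cut to an allylic alcohol plus a terminal alkyne (6-exo-dig), the butenolide C=C and lactone C–O to a 1,2-diol plus a crotonoyl-acetyl unit (Knoevenagel), and the propargylic C–C bond to an epoxy alcohol derived from (R)-citronellal.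
- Forward ring order: butenolide (step 8), dihydropyran (step 10), eight-membered carbocycle by ring expansion (step 11), cyclopropane (step 13).
- Stereochemistry: the side-chain methyl centre comes from (R)-citronellal. The ring CH that carries the side chain comes from Sharpless epoxidation and invertive alkynylalane opening. The carbinol set by CBS reduction is relayed to the ring methyl centre through the chair Claisen array with the (E)-propenyl group. The O-bearing ring carbon is set by CBS reduction anti to the side chain, and the cyclopropane by hydroxyl direction, anti to the methyl.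

Key step: step 11

Remark: the final ene reaction is expected to give the target together with the regioisomeric secondary allylic hydroperoxides, from which it is separated by chromatography.

**Route**

Step 1
Reactants: 1 (R)-citronellal
Product: 3 (2R)-2,6-dimethylhept-5-enal, via enamine 2 (not isolated)
Conditions: piperidine, K2CO3, Et2O, 0 °C → rt; filter, concentrate; then CuCl (cat.), O2 (1 atm), MeCN, 0 °C
Reagents that add atoms: dioxygen (O=O)
Why: Enamine formation followed by copper-catalysed aerobic cleavage of the enamine C=C bond removes C-1 of the aldehyde (one-carbon degradation); the methyl stereocentre is not involved and ends α to the new formyl group under neutral conditions, the amine being consumed as the formamide.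

Step 2
Reactants: 3 (2R)-2,6-dimethylhept-5-enal; 4 triethyl phosphonoacetate
Product: 5 ethyl (2E,4R)-4,8-dimethylnona-2,7-dienoate
Conditions: LiCl, DBU, MeCN, 0 °C → rt
Reagents that add atoms: none
Why: Horner–Wadsworth–Emmons olefination under mild LiCl/DBU conditions should give the (E)-enoate without epimerising the α-stereocentre of the aldehyde.

Step 3
Reactants: 5 ethyl (2E,4R)-4,8-dimethylnona-2,7-dienoate
Product: 6 (2E,4R)-4,8-dimethylnona-2,7-dien-1-ol
Conditions: DIBAL-H, CH2Cl2, −78 °C
Reagents that add atoms: none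
Why: DIBAL-H effects 1,2-reduction of the enoate to the (E)-allylic alcohol and leaves the remote trisubstituted alkene untouched.

Step 4
Reactants: 6 (2E,4R)-4,8-dimethylnona-2,7-dien-1-ol
Product: 7 [(2R,3R)-3-[(2R)-6-methylhept-5-en-2-yl]oxiran-2-yl]methanol
Conditions: Ti(OiPr)4 (cat.), D-(−)-diethyl tartrate (cat.), t-BuOOH, 4 Å MS, CH2Cl2, −20 °C
Reagents that add atoms: tert-butyl hydroperoxide (CC(C)(C)OO)
Why: Sharpless asymmetric epoxidation is specific for the allylic-alcohol alkene and, with D-(−)-tartrate, should give the (2R,3R)-epoxy alcohol under reagent control, independent of the adjacent methyl stereocentre.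

Step 5
Reactants: 7 [(2R,3R)-3-[(2R)-6-methylhept-5-en-2-yl]oxiran-2-yl]methanol; 8 ethynyltrimethylsilane
Product: 10 (2S,3R,4R)-3-ethynyl-4,8-dimethylnon-7-ene-1,2-diol, via silylalkyne diol 9 (not isolated)
Conditions: 8, n-BuLi, PhMe, 0 °C; Et2AlCl; then 7, 0 °C → rt; Rochelle-salt work-up; then K2CO3 (cat.), MeOH, rt
Reagents that add atoms: none
Why: The aluminium alkoxide of the 2,3-epoxy alcohol directs the alkynylalane to C-3 (SN2 opening with inversion), which fixes the future ring CH stereocentre as a configurationally stable propargylic carbon; carbonate in methanol then cleaves the C–Si bond.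

Step 6
Reactants: 11 Meldrum's acid; 12 (E)-crotonic acid
Product: 13 5-[(2E)-1-hydroxybut-2-en-1-ylidene]-2,2-dimethyl-1,3-dioxane-4,6-dione
Conditions: DCC, DMAP, CH2Cl2, 0 °C → rt
Reagents that add atoms: none
Why: Carbodiimide-mediated C-acylation of Meldrum's acid with the (E)-enoic acid gives the acyl Meldrum's acid, a storable equivalent of the crotonoyl-acetyl unit with secured (E)-geometry.

Step 7
Reactants: 10 (2S,3R,4R)-3-ethynyl-4,8-dimethylnon-7-ene-1,2-diol; 13 5-[(2E)-1-hydroxybut-2-en-1-ylidene]-2,2-dimethyl-1,3-dioxane-4,6-dione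
Product: 14 (2S,3R,4R)-3-ethynyl-2-hydroxy-4,8-dimethylnon-7-en-1-yl (4E)-3-oxohex-4-enoate
Conditions: 13 (1.0 equiv, slow addition), PhMe, 80 °C
Reagents that add atoms: none
Why: On heating, the acyl Meldrum's acid loses acetone and CO2 and acylates the unhindered primary hydroxyl in preference to the neopentyl-like secondary one (β-keto ester formation by acylketene trapping).

Step 8
Reactants: 14 (2S,3R,4R)-3-ethynyl-2-hydroxy-4,8-dimethylnon-7-en-1-yl (4E)-3-oxohex-4-enoate
Product: 16 3-[(2E)-but-2-enoyl]-4-[(3R,4R)-4,8-dimethylnon-7-en-1-yn-3-yl]furan-2(5H)-one, via keto ester 15 (not isolated)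
Conditions: Dess–Martin periodinane, pyridine, CH2Cl2, 0 °C; then Et3N (cat.), 0 °C → rt
Reagents that add atoms: none
Why: Dess–Martin oxidation of the secondary alcohol gives the α-acyloxy ketone, whose β-keto ester methylene then closes the butenolide by an intramolecular Knoevenagel condensation (5-exo aldol addition and dehydration) under a weak amine–acetate buffer chosen to spare the propargylic stereocentre.

Step 9
Reactants: 16 3-[(2E)-but-2-enoyl]-4-[(3R,4R)-4,8-dimethylnon-7-en-1-yn-3-yl]furan-2(5H)-one
Product: 17 3-[(1R,2E)-1-hydroxybut-2-en-1-yl]-4-[(3R,4R)-4,8-dimethylnon-7-en-1-yn-3-yl]furan-2(5H)-one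
Conditions: (S)-2-methyl-CBS-oxazaborolidine (0.5 equiv), catecholborane, PhMe, −78 °C
Reagents that add atoms: none
Why: Corey–Bakshi–Shibata reduction of the cross-conjugated ketone (1,2-selective), with the tetrasubstituted butenolide carbon as the large group and the (E)-propenyl group as the small one, should set the (R)-carbinol with the (S)-catalyst.

Step 10
Reactants: 17 3-[(1R,2E)-1-hydroxybut-2-en-1-yl]-4-[(3R,4R)-4,8-dimethylnon-7-en-1-yn-3-yl]furan-2(5H)-one
Product: 18 (4R,7S)-6-methylidene-7-[(2R)-6-methylhept-5-en-2-yl]-4-[(1E)-prop-1-en-1-yl]-6,7-dihydro-1H-furo[3,4-c]pyran-3(4H)-one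
Conditions: AuCl (5 mol %), K2CO3 (10 mol %), MeCN, rt; filtration through Et3N-deactivated alumina
Reagents that add atoms: none
Why: Gold(I)-catalysed 6-exo-dig hydroalkoxylation of the terminal alkyne by the allylic hydroxyl (alkynol cycloisomerisation) closes the dihydropyran and gives the exocyclic enol ether under weakly basic conditions that keep the C=CH2 bond exocyclic; no stereocentre is changed.

Step 11
Reactants: 18 (4R,7S)-6-methylidene-7-[(2R)-6-methylhept-5-en-2-yl]-4-[(1E)-prop-1-en-1-yl]-6,7-dihydro-1H-furo[3,4-c]pyran-3(4H)-one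
Product: 19 (4S,7R,8Z)-7-methyl-4-[(2R)-6-methylhept-5-en-2-yl]-6,7-dihydrocycloocta[c]furan-1,5(3H,4H)-dione
Conditions: PhMe (degassed), base-washed sealed tube, 130 °C; concentrate and use directly
Reagents that add atoms: none
Why: A concerted [3,3]-sigmatropic (Claisen) shift of the allyl vinyl ether CH2=C–O–CH–CH=CH(CH3) embedded in the pyran breaks the doubly allylic O–C4 bond while the exocyclic methylene carbon bonds to the propenyl terminus, and the ring oxygen becomes the C5 ketone. The closest known reaction type is the thermal Claisen ring expansion of 2-methylene-6-vinyltetrahydropyrans to cyclooct-4-enones. The eight-membered carbocycle closes by this C–C bond formation through a chair-like six-atom array bridged across C-4 and C-6 of the pyran (oxabicyclo[3.3.1]-type transition state), which leaves the new ring alkene cis. The new methyl-bearing stereocentre (7R in 19) is set by chirality transfer from the (4R) carbinol carbon: the (E)-propenyl methyl sits exo (pseudo-equatorial) in the chair array, and the propenyl group is axial on the face it shares with the side chain, which stays pseudo-equatorial. The step needs chair over boat selectivity and no enolisation of the side-chain-bearing carbon next to the new ketone; the (E)-alkene geometry, the cis 4,7-relationship and strictly neutral conditions should secure both, with ketone formation and diene conjugation as driving force.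

Step 12
Reactants: 19 (4S,7R,8Z)-7-methyl-4-[(2R)-6-methylhept-5-en-2-yl]-6,7-dihydrocycloocta[c]furan-1,5(3H,4H)-dione
Product: 20 (4S,5R,7R,8Z)-5-hydroxy-7-methyl-4-[(2R)-6-methylhept-5-en-2-yl]-4,5,6,7-tetrahydrocycloocta[c]furan-1(3H)-one
Conditions: (S)-2-methyl-CBS-oxazaborolidine (0.5 equiv), catecholborane, PhMe, −78 → −40 °C
Reagents that add atoms: none
Why: CBS reduction with the (S)-catalyst, matched with the substrate bias for hydride attack anti to the neighbouring side chain, should give the (5R)-alcohol with OH cis to the side chain under non-basic conditions that do not enolise the acidic α-carbon.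

Step 13
Reactants: 20 (4S,5R,7R,8Z)-5-hydroxy-7-methyl-4-[(2R)-6-methylhept-5-en-2-yl]-4,5,6,7-tetrahydrocycloocta[c]furan-1(3H)-one
Product: 21 (4S,5R,7R,8S,9S)-5-hydroxy-7-methyl-4-[(2R)-6-methylhept-5-en-2-yl]-8,9-methano-4,5,6,7,8,9-hexahydrocycloocta[c]furan-1(3H)-one (cyclopropane CH2 cis to the 5-OH and to the side chain, trans to the 7-methyl)
Conditions: Et2Zn, CH2I2, CH2Cl2, −15 → 0 °C
Reagents that add atoms: diiodomethane (ICI)
Why: In this hydroxyl-directed Simmons–Smith (Furukawa) cyclopropanation the zinc alkoxide delivers CH2 across the ring to the cis-disubstituted alkene on the hydroxyl face, which is also the face anti to the allylic methyl group, and the directed reaction should outpace attack on the undirected side-chain alkene and the electron-poor butenolide alkene.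

Step 14
Reactants: 21 (4S,5R,7R,8S,9S)-5-hydroxy-7-methyl-4-[(2R)-6-methylhept-5-en-2-yl]-8,9-methano-4,5,6,7,8,9-hexahydrocycloocta[c]furan-1(3H)-one
Product: 22 the 5-O-acetate of 21
Conditions: Ac2O, pyridine, DMAP (cat.), CH2Cl2, rt
Reagents that add atoms: acetic anhydride (CC(=O)OC(C)=O)
Why: DMAP-catalysed acylation of the hindered secondary alcohol gives the acetate without affecting the lactone or the cyclopropane.

Step 15
Reactants: 22 the 5-O-acetate of 21
Product: 23 CNP0205234.1, i.e. 22 with the side chain (2R,4E)-6-hydroperoxy-6-methylhept-4-en-2-yl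
Conditions: O2, visible light, tetraphenylporphyrin (cat.), CH2Cl2, 0 °C; chromatography
Reagents that add atoms: dioxygen (O=O)
Why: In this Schenck ene reaction singlet oxygen attacks only the electron-rich trisubstituted alkene, and C–O bonding at the dimethyl-substituted carbon with abstraction of an allylic CH2 hydrogen gives the tertiary hydroperoxide with the (E)-disubstituted alkene, the regioisomers from methyl-hydrogen abstraction being removed by chromatography.

**Compound list**

1 | (R)-citronellal, (3R)-3,7-dimethyloct-6-enal | O=CC[C@H](C)CCC=C(C)C | starting material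
2 | 1-[(1E,3R)-3,7-dimethylocta-1,6-dien-1-yl]piperidine | N1(CCCCC1)/C=C/[C@H](C)CCC=C(C)C | intermediate
3 | (2R)-2,6-dimethylhept-5-enal | O=C[C@H](C)CCC=C(C)C | intermediate
4 | triethyl phosphonoacetate | CCOC(=O)CP(=O)(OCC)OCC | starting material
5 | ethyl (2E,4R)-4,8-dimethylnona-2,7-dienoate | CCOC(=O)/C=C/[C@H](C)CCC=C(C)C | intermediate
6 | (2E,4R)-4,8-dimethylnona-2,7-dien-1-ol | OC/C=C/[C@H](C)CCC=C(C)C | intermediate
7 | [(2R,3R)-3-[(2R)-6-methylhept-5-en-2-yl]oxiran-2-yl]methanol | OC[C@H]1O[C@@H]1[C@H](C)CCC=C(C)C | intermediate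
8 | ethynyltrimethylsilane | C#C[Si](C)(C)C | starting material
9 | (2S,3R,4R)-4,8-dimethyl-3-[(trimethylsilyl)ethynyl]non-7-ene-1,2-diol | C[Si](C)(C)C#C[C@@H]([C@H](C)CCC=C(C)C)[C@H](O)CO | intermediate
10 | (2S,3R,4R)-3-ethynyl-4,8-dimethylnon-7-ene-1,2-diol | C#C[C@@H]([C@H](C)CCC=C(C)C)[C@H](O)CO | intermediate
11 | Meldrum's acid, 2,2-dimethyl-1,3-dioxane-4,6-dione | CC1(C)OC(=O)CC(=O)O1 | starting material
12 | (E)-crotonic acid | C/C=C/C(=O)O | starting material
13 | 5-[(2E)-1-hydroxybut-2-en-1-ylidene]-2,2-dimethyl-1,3-dioxane-4,6-dione | C/C=C/C(O)=C1C(=O)OC(C)(C)OC1=O | intermediate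
14 | (2S,3R,4R)-3-ethynyl-2-hydroxy-4,8-dimethylnon-7-en-1-yl (4E)-3-oxohex-4-enoate | C#C[C@@H]([C@H](C)CCC=C(C)C)[C@H](O)COC(=O)CC(=O)/C=C/C | intermediate
15 | (3R,4R)-3-ethynyl-4,8-dimethyl-2-oxonon-7-en-1-yl (4E)-3-oxohex-4-enoate | C#C[C@@H]([C@H](C)CCC=C(C)C)C(=O)COC(=O)CC(=O)/C=C/C | intermediate
16 | 3-[(2E)-but-2-enoyl]-4-[(3R,4R)-4,8-dimethylnon-7-en-1-yn-3-yl]furan-2(5H)-one | C#C[C@@H]([C@H](C)CCC=C(C)C)C1=C(C(=O)/C=C/C)C(=O)OC1 | intermediate
17 | 3-[(1R,2E)-1-hydroxybut-2-en-1-yl]-4-[(3R,4R)-4,8-dimethylnon-7-en-1-yn-3-yl]furan-2(5H)-one | C#C[C@@H]([C@H](C)CCC=C(C)C)C1=C([C@H](O)/C=C/C)C(=O)OC1 | intermediate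
18 | (4R,7S)-6-methylidene-7-[(2R)-6-methylhept-5-en-2-yl]-4-[(1E)-prop-1-en-1-yl]-6,7-dihydro-1H-furo[3,4-c]pyran-3(4H)-one (propenyl and side chain cis on the pyran) | C=C1O[C@H](/C=C/C)C2=C(COC2=O)[C@@H]1[C@H](C)CCC=C(C)C | intermediate
19 | (4S,7R,8Z)-7-methyl-4-[(2R)-6-methylhept-5-en-2-yl]-6,7-dihydrocycloocta[c]furan-1,5(3H,4H)-dione | O=C1C[C@@H](C)/C=C\C2=C(COC2=O)[C@@H]1[C@H](C)CCC=C(C)C | intermediate
20 | (4S,5R,7R,8Z)-5-hydroxy-7-methyl-4-[(2R)-6-methylhept-5-en-2-yl]-4,5,6,7-tetrahydrocycloocta[c]furan-1(3H)-one | O[C@@H]1C[C@@H](C)/C=C\C2=C(COC2=O)[C@@H]1[C@H](C)CCC=C(C)C | intermediate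
21 | (4S,5R,7R,8S,9S)-5-hydroxy-7-methyl-4-[(2R)-6-methylhept-5-en-2-yl]-8,9-methano-4,5,6,7,8,9-hexahydrocycloocta[c]furan-1(3H)-one (cyclopropane cis to OH and side chain, trans to methyl) | O[C@@H]1C[C@@H](C)[C@@H]2C[C@@H]2C2=C(COC2=O)[C@@H]1[C@H](C)CCC=C(C)C | intermediate
22 | 5-O-acetate of 21 | CC(=O)O[C@@H]1C[C@@H](C)[C@@H]2C[C@@H]2C2=C(COC2=O)[C@@H]1[C@H](C)CCC=C(C)C | intermediate
23 | CNP0205234.1: 22 with the side chain (2R,4E)-6-hydroperoxy-6-methylhept-4-en-2-yl | CC(=O)O[C@@H]1C[C@@H](C)[C@@H]2C[C@@H]2C2=C(COC2=O)[C@@H]1[C@H](C)C/C=C/C(C)(C)OO | target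

**Step count and risks**

Total steps: 15. Longest linear sequence: 14 steps (steps 1–5 and 7–15, from (R)-citronellal); step 6 is a one-step side branch.

Steps most likely to fail:

Step 8. The amine may deprotonate the propargylic carbon of keto ester 15 or of the doubly activated product 16, which would epimerise that centre or isomerise the alkyne to an allene; cyclodehydration at the hindered ketone may also be sluggish. The fallback sets out from 10 and comes back at 16. The primary hydroxyl of 10 is esterified with 2-bromo-2-(diethoxyphosphoryl)acetic acid (DCC, cat. DMAP) to the bromophosphonoacetate F1, and Dess–Martin oxidation gives the ketone F2. An intramolecular Horner–Wadsworth–Emmons olefination (LiCl, iPr2NEt, MeCN, 0 °C) then closes the α-bromobutenolide F3, which is not doubly activated. A Nozaki–Hiyama–Kishi coupling of F3 with (E)-crotonaldehyde (CrCl2, cat. NiCl2, DMF) gives the epimeric allylic alcohols F4, and neutral MnO2 oxidation returns the route to 16, so the acidic 3-acyl butenolide only arises in a base-free step.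

Step 10. The exocyclic C=C bond may migrate into conjugation with the butenolide, the enol ether may be hydrated, or it may rearrange prematurely on the Lewis-acidic gold. The fallback sets out from 17 and comes back at 18. Lindlar semihydrogenation of the alkyne gives the vinyl compound F5. N-(Phenylseleno)phthalimide with catalytic camphorsulfonic acid effects a 6-exo selenoetherification to the 2-(phenylselanylmethyl)dihydropyran F6. Periodate oxidation gives the selenoxide F7, whose syn-elimination can only take the ring hydrogen on the ether carbon and so should deliver the exocyclic enol ether 18 under neutral conditions.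

Step 13. The carbenoid may also cyclopropanate the electron-rich trisubstituted side-chain alkene, and transannular direction by the hydroxyl may be weak. The fallback sets out from 20 and comes back at 22. Alcohol 20 is acetylated first (Ac2O, pyridine, DMAP) to the diene acetate F8. F8 is then cyclopropanated with diazomethane and catalytic Pd(OAc)2 in Et2O at 0 °C. This method discriminates by degree of substitution (the cis-disubstituted ring alkene reacts, the trisubstituted one does not) and should add on the face anti to the allylic methyl group, giving 22 directly.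

**Further compounds**

F1 | step 8 | (2S,3R,4R)-3-ethynyl-2-hydroxy-4,8-dimethylnon-7-en-1-yl 2-bromo-2-(diethoxyphosphoryl)acetate | C#C[C@@H]([C@H](C)CCC=C(C)C)[C@H](O)COC(=O)C(Br)P(=O)(OCC)OCC
F2 | step 8 | (3R,4R)-3-ethynyl-4,8-dimethyl-2-oxonon-7-en-1-yl 2-bromo-2-(diethoxyphosphoryl)acetate | C#C[C@@H]([C@H](C)CCC=C(C)C)C(=O)COC(=O)C(Br)P(=O)(OCC)OCC
F3 | step 8 | 3-bromo-4-[(3R,4R)-4,8-dimethylnon-7-en-1-yn-3-yl]furan-2(5H)-one | C#C[C@@H]([C@H](C)CCC=C(C)C)C1=C(Br)C(=O)OC1
F4 | step 8 | 3-[(2E)-1-hydroxybut-2-en-1-yl]-4-[(3R,4R)-4,8-dimethylnon-7-en-1-yn-3-yl]furan-2(5H)-one (carbinol epimers) | C#C[C@@H]([C@H](C)CCC=C(C)C)C1=C(C(O)/C=C/C)C(=O)OC1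
F5 | step 10 | 3-[(1R,2E)-1-hydroxybut-2-en-1-yl]-4-[(3S,4R)-4,8-dimethylnona-1,7-dien-3-yl]furan-2(5H)-one | C=C[C@@H]([C@H](C)CCC=C(C)C)C1=C([C@H](O)/C=C/C)C(=O)OC1
F6 | step 10 | (4R,7S)-7-[(2R)-6-methylhept-5-en-2-yl]-6-[(phenylselanyl)methyl]-4-[(1E)-prop-1-en-1-yl]-6,7-dihydro-1H-furo[3,4-c]pyran-3(4H)-one (C-6 epimers) | c1ccc(cc1)[Se]CC1O[C@H](/C=C/C)C2=C(COC2=O)[C@@H]1[C@H](C)CCC=C(C)C
F7 | step 10 | selenoxide of F6, 6-[(phenylseleninyl)methyl] compound | O=[Se](CC1O[C@H](/C=C/C)C2=C(COC2=O)[C@@H]1[C@H](C)CCC=C(C)C)c1ccccc1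
F8 | step 13 | (4S,5R,7R,8Z)-7-methyl-4-[(2R)-6-methylhept-5-en-2-yl]-1-oxo-1,3,4,5,6,7-hexahydrocycloocta[c]furan-5-yl acetate | CC(=O)O[C@@H]1C[C@@H](C)/C=C\C2=C(COC2=O)[C@@H]1[C@H](C)CCC=C(C)C
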